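Ring B (C5–C10, drimane numbering) carries oxygen at C6 and at C9, para to each other across the C7=C8 bond, with methyl-type carbons on C8 and C10: it is 2,6-dimethyl-1,4-benzoquinone in disguise. The carbocyclic ring A (C1–C4, C5, C10) is therefore disconnected across C10–C1 and C5–C4 to this flat, symmetric quinone and 4-methylpenta-1,3-diene. One catalytic enantioselective Diels–Alder reaction closes ring A, installs the C4 gem-dimethyl group and fixes the quaternary C10 centre, from which C5, C9 and C6 are later relayed by substrate control. C11 and the acyl group are added afterwards; C12 is oxidised late.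

Key step: step 1

Remark on numbering: locants in the Why lines and in the fallbacks are drimane locants (ring A: C1–C5 and C10; ring B: C5–C10; C4 carries the gem-dimethyl group, C10 the angular methyl, C11 is the carbon on C9, C12 the carbon on C8); compound names use naphthalene locants.
Assumption: the (R)-configured catalyst is taken to give the (8aS) cycloadduct; should the sense of induction be the opposite, its (S) enantiomer is used.
Remark: the target is made as the open hydroxy acid aldehyde that is drawn; in solution it may be in equilibrium with its cyclic lactol (pseudo-acid) tautomer.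

Step 1
Reactants: 1 2,6-dimethyl-1,4-benzoquinone; 2 4-methylpenta-1,3-diene
Product: 3 (4aR,8aS)-2,5,5,8a-tetramethyl-4a,5,8,8a-tetrahydronaphthalene-1,4-dione (cis-fused cycloadduct)
Conditions: (R)-3,3-diphenyl-1-(2-methylphenyl)tetrahydro-1H,3H-pyrrolo[1,2-c][1,3,2]oxazaborole protonated by HN(SO2CF3)2 (20 mol%), excess 2, CH2Cl2, −78 to −20 °C
Reagents that add atoms: none
Why: The protonated oxazaborolidine binds the less hindered quinone carbonyl (C6=O, flanked by two C–H) and lowers the LUMO of the adjacent C5=C10 bond, so that the diene adds in a concerted but asynchronous [4+2] cycloaddition in which its unsubstituted CH2 terminus (C1) bonds ahead to the methyl-bearing β-carbon C10 and its dimethyl-substituted terminus (C4) closes onto C5. The closest known reaction type is the oxazaborolidinium-catalysed enantioselective Diels–Alder reaction of 2,6-dimethyl-1,4-benzoquinone with simple 1,3-dienes. Ring A is closed by this intermolecular [4+2] cycloaddition, which makes the C10–C1 and C5–C4 bonds in one suprafacial event and leaves the C2=C3 bond as its trace. The quaternary centre C10 is set by the catalyst, which blocks one face of the bound enone; C5 follows as cis from the suprafacial addition and is deliberately reset in step 3. The step needs regioselectivity (C1 to C10, not to C5), secured by the polarisation of the coordinated enone and by the avoidance of a bond between two fully substituted carbons, and it needs no choice between the two quinone C=C bonds, because the twofold axis of 1 makes them lead to the same adduct.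

Step 2
Reactants: 3 (4aR,8aS)-2,5,5,8a-tetramethyl-4a,5,8,8a-tetrahydronaphthalene-1,4-dione
Product: 4 (4aR,8aS)-2,5,5,8a-tetramethyl-4a,5,6,7,8,8a-hexahydronaphthalene-1,4-dione (cis-fused)
Conditions: H2 (1 atm), RhCl(PPh3)3 (5 mol%), toluene/EtOH, 23 °C
Reagents that add atoms: none
Why: Homogeneous hydrogenation with RhCl(PPh3)3 should reduce the unconjugated cis-disubstituted C2=C3 bond and leave the trisubstituted, electron-poor C7=C8 bond of the ene-dione alone; no stereocenter is formed.

Step 3
Reactants: 4 (4aR,8aS)-2,5,5,8a-tetramethyl-4a,5,6,7,8,8a-hexahydronaphthalene-1,4-dione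
Product: 6 (4aS,8aS)-2,5,5,8a-tetramethyl-4a,5,6,7,8,8a-hexahydronaphthalene-1,4-dione (trans-fused), via silyl dienol ether 5 (not isolated)
Conditions: LDA, TMSCl (in situ quench), THF, −78 °C; then 1 M HCl, THF, −20 °C; used at once in step 4
Reagents that add atoms: none
Why: Kinetic α′-deprotonation of the C6 enone at C5 with in situ silylation should give the cross-conjugated silyl dienol ether 5 with C5 trigonal, and kinetic protonation of this silyl enol ether by cold acid should deliver the proton to C5 from the α face, opposite the two axial methyl groups on C4 and C10 that flank the β face, which sets the trans ring fusion.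

Step 4
Reactants: 6 (4aS,8aS)-2,5,5,8a-tetramethyl-4a,5,6,7,8,8a-hexahydronaphthalene-1,4-dione; 7 tert-butyl vinyl ether
Product: 8 (4S,4aS,8aS)-4-(1-tert-butoxyethenyl)-4-hydroxy-3,4a,8,8-tetramethyl-4a,5,6,7,8,8a-hexahydronaphthalen-1(4H)-one
Conditions: 7, t-BuLi, THF, −78 to 0 °C; then anhydrous CeCl3, −78 °C; then 6, THF, −78 °C; aqueous NH4Cl (pH 7 work-up)
Reagents that add atoms: none
Why: 1,2-Addition of the weakly basic organocerium form of an α-lithiated vinyl ether (an ester-carbonyl anion equivalent) should occur at C9, whose α-axial trajectory anti to the axial C10 methyl is open, and not at C6, which is screened on its β face by the syn-axial C10 and C4 methyls and on its α face by the C4 gem-dimethyl group, so that C11 enters α and the new hydroxyl is 9β; once C9 is tetrahedral the trans fusion at C5 is also the thermodynamic one.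

Step 5
Reactants: 8 (4S,4aS,8aS)-4-(1-tert-butoxyethenyl)-4-hydroxy-3,4a,8,8-tetramethyl-4a,5,6,7,8,8a-hexahydronaphthalen-1(4H)-one
Product: 9 tert-butyl (1S,4aS,8aS)-1-hydroxy-2,5,5,8a-tetramethyl-4-oxo-1,4,4a,5,6,7,8,8a-octahydronaphthalene-1-carboxylate
Conditions: O3, CH2Cl2, pyridine (cat.), −78 °C, to the indicator end point; then Me2S
Reagents that add atoms: ozone, [O-][O+]=O
Why: Ozonolysis should cleave the electron-rich enol ether C=C far faster than the electron-poor enone C7=C8 bond and turn the alkoxy-bearing carbon into the ester carbonyl (ozonolysis of an enol ether to an ester) without touching a stereocenter.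

Step 6
Reactants: 9 tert-butyl (1S,4aS,8aS)-1-hydroxy-2,5,5,8a-tetramethyl-4-oxo-1,4,4a,5,6,7,8,8a-octahydronaphthalene-1-carboxylate
Product: 10 tert-butyl (1S,4R,4aS,8aS)-1,4-dihydroxy-2,5,5,8a-tetramethyl-1,4,4a,5,6,7,8,8a-octahydronaphthalene-1-carboxylate
Conditions: NaBH4, CeCl3·7H2O, MeOH, −78 °C
Reagents that add atoms: none
Why: Luche reduction should give clean 1,2-reduction of the C6 enone, with hydride arriving from the α face because the β face is closed by the syn-axial methyl groups on C10 and C4, so that the axial 6β-alcohol results.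

Step 7
Reactants: 10 tert-butyl (1S,4R,4aS,8aS)-1,4-dihydroxy-2,5,5,8a-tetramethyl-1,4,4a,5,6,7,8,8a-octahydronaphthalene-1-carboxylate; 11 (2E,4E,6E)-octa-2,4,6-trienoic acid
Product: 13 tert-butyl (1S,4R,4aS,8aS)-1-hydroxy-2,5,5,8a-tetramethyl-4-[(2E,4E,6E)-octa-2,4,6-trienoyloxy]-1,4,4a,5,6,7,8,8a-octahydronaphthalene-1-carboxylate, via mixed anhydride 12 (not isolated)
Conditions: 11, 2,4,6-trichlorobenzoyl chloride, Et3N, toluene, 23 °C; then 10, DMAP, toluene, 40 °C
Reagents that add atoms: none
Why: In this Yamaguchi esterification DMAP should open the mixed anhydride 12 at the trienoyl carbonyl and the acylpyridinium should acylate the secondary 6β-hydroxyl with retention at C6, while the tertiary 9-hydroxyl next to two quaternary carbons stays free.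

Step 8
Reactants: 13 tert-butyl (1S,4R,4aS,8aS)-1-hydroxy-2,5,5,8a-tetramethyl-4-[(2E,4E,6E)-octa-2,4,6-trienoyloxy]-1,4,4a,5,6,7,8,8a-octahydronaphthalene-1-carboxylate
Product: 14 tert-butyl (1R,4R,4aS,8aS)-2-formyl-1-hydroxy-5,5,8a-trimethyl-4-[(2E,4E,6E)-octa-2,4,6-trienoyloxy]-1,4,4a,5,6,7,8,8a-octahydronaphthalene-1-carboxylate
Conditions: SeO2, 1,4-dioxane, 80 °C
Reagents that add atoms: selenium dioxide, O=[Se]=O
Why: Riley oxidation (ene reaction of SeO2, then [2,3]-sigmatropic shift and further oxidation) should attack the C12 methyl group, the only hydrogen-bearing allylic position on the more substituted alkene carbon C8, and carry it to the enal, while the conjugated trienoate is an electron-poor and therefore poor ene partner; no stereocenter changes (the C9 descriptor changes only by priority).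

Step 9
Reactants: 14 tert-butyl (1R,4R,4aS,8aS)-2-formyl-1-hydroxy-5,5,8a-trimethyl-4-[(2E,4E,6E)-octa-2,4,6-trienoyloxy]-1,4,4a,5,6,7,8,8a-octahydronaphthalene-1-carboxylate
Product: 15 (1R,4R,4aS,8aS)-2-formyl-1-hydroxy-5,5,8a-trimethyl-4-[(2E,4E,6E)-octa-2,4,6-trienoyloxy]-1,4,4a,5,6,7,8,8a-octahydronaphthalene-1-carboxylic acid (target)
Conditions: CF3CO2H, CH2Cl2, 0 °C
Reagents that add atoms: none
Why: Acidolysis of the tert-butyl ester (loss of isobutene through the tert-butyl cation) should free the C11 acid without hydrolysing the trienoate and without ionising the tertiary C9–O bond, which is deactivated by the adjacent carboxyl and enal groups.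

Compound list
1 | 2,6-dimethyl-1,4-benzoquinone | CC1=CC(=O)C=C(C)C1=O | starting material
2 | 4-methylpenta-1,3-diene | C=CC=C(C)C | starting material
3 | (4aR,8aS)-2,5,5,8a-tetramethyl-4a,5,8,8a-tetrahydronaphthalene-1,4-dione | O=C1C=C(C)C(=O)[C@@]2(C)CC=CC(C)(C)[C@@H]12 | intermediate
4 | (4aR,8aS)-2,5,5,8a-tetramethyl-4a,5,6,7,8,8a-hexahydronaphthalene-1,4-dione | O=C1C=C(C)C(=O)[C@@]2(C)CCCC(C)(C)[C@@H]12 | intermediate
5 | (S)-2,5,5,8a-tetramethyl-4-(trimethylsilyloxy)-6,7,8,8a-tetrahydronaphthalen-1(5H)-one | O=C1C(C)=CC(O[Si](C)(C)C)=C2C(C)(C)CCC[C@]12C | intermediate (not isolated)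
6 | (4aS,8aS)-2,5,5,8a-tetramethyl-4a,5,6,7,8,8a-hexahydronaphthalene-1,4-dione | O=C1C=C(C)C(=O)[C@@]2(C)CCCC(C)(C)[C@H]12 | intermediate
7 | tert-butyl vinyl ether | C=COC(C)(C)C | starting material
8 | (4S,4aS,8aS)-4-(1-tert-butoxyethenyl)-4-hydroxy-3,4a,8,8-tetramethyl-4a,5,6,7,8,8a-hexahydronaphthalen-1(4H)-one | O=C1C=C(C)[C@@](O)(C(=C)OC(C)(C)C)[C@@]2(C)CCCC(C)(C)[C@H]12 | intermediate
9 | tert-butyl (1S,4aS,8aS)-1-hydroxy-2,5,5,8a-tetramethyl-4-oxo-1,4,4a,5,6,7,8,8a-octahydronaphthalene-1-carboxylate | O=C1C=C(C)[C@@](O)(C(=O)OC(C)(C)C)[C@@]2(C)CCCC(C)(C)[C@H]12 | intermediate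
10 | tert-butyl (1S,4R,4aS,8aS)-1,4-dihydroxy-2,5,5,8a-tetramethyl-1,4,4a,5,6,7,8,8a-octahydronaphthalene-1-carboxylate | O[C@@H]1C=C(C)[C@@](O)(C(=O)OC(C)(C)C)[C@@]2(C)CCCC(C)(C)[C@H]12 | intermediate
11 | (2E,4E,6E)-octa-2,4,6-trienoic acid | C/C=C/C=C/C=C/C(=O)O | starting material
12 | (2E,4E,6E)-octa-2,4,6-trienoic 2,4,6-trichlorobenzoic anhydride | C/C=C/C=C/C=C/C(=O)OC(=O)c1c(Cl)cc(Cl)cc1Cl | intermediate (not isolated)
13 | tert-butyl (1S,4R,4aS,8aS)-1-hydroxy-2,5,5,8a-tetramethyl-4-[(2E,4E,6E)-octa-2,4,6-trienoyloxy]-1,4,4a,5,6,7,8,8a-octahydronaphthalene-1-carboxylate | C/C=C/C=C/C=C/C(=O)O[C@@H]1C=C(C)[C@@](O)(C(=O)OC(C)(C)C)[C@@]2(C)CCCC(C)(C)[C@H]12 | intermediate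
14 | tert-butyl (1R,4R,4aS,8aS)-2-formyl-1-hydroxy-5,5,8a-trimethyl-4-[(2E,4E,6E)-octa-2,4,6-trienoyloxy]-1,4,4a,5,6,7,8,8a-octahydronaphthalene-1-carboxylate | C/C=C/C=C/C=C/C(=O)O[C@@H]1C=C(C=O)[C@@](O)(C(=O)OC(C)(C)C)[C@@]2(C)CCCC(C)(C)[C@H]12 | intermediate
15 | (1R,4R,4aS,8aS)-2-formyl-1-hydroxy-5,5,8a-trimethyl-4-[(2E,4E,6E)-octa-2,4,6-trienoyloxy]-1,4,4a,5,6,7,8,8a-octahydronaphthalene-1-carboxylic acid | C/C=C/C=C/C=C/C(=O)O[C@@H]1C=C(C=O)[C@@](O)(C(=O)O)[C@@]2(C)CCCC(C)(C)[C@H]12 | target

Total step count: 9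
Longest linear sequence: 9 steps (1 and 2 to 15)

Steps most likely to fail

Step 1. The diene may react too slowly, because its Z-methyl group disfavours the s-cis conformer; acid-induced oligomerisation of the diene, or a stepwise addition that closes through oxygen or to a four-membered ring, could then outrun the cycloaddition. The fallback sets out from 1 and uses the more electron-rich 4-methyl-2-(trimethylsilyloxy)penta-1,3-diene F1, made from mesityl oxide with LDA and TMSCl, under the same catalyst. This should give the cis-fused cycloadduct (4aR,8aS)-2,5,5,8a-tetramethyl-7-(trimethylsilyloxy)-4a,5,8,8a-tetrahydronaphthalene-1,4-dione F2 with the same regiochemistry (silyl enol ether at C2=C3). CsF and PhNTf2 in DME would turn it into the enol triflate (4aR,8aS)-3,8,8,8a-tetramethyl-5,8-dioxo-1,4a,5,8,8a-... ring A enol triflate F3 (triflate on C2), and Pd(OAc)2, PPh3, HCO2H and Et3N would reduce the C–O bond to C–H, which comes back to the route at 3.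

Step 3. Deprotonation may take place at the C12 methyl group (γ to the C6 carbonyl) instead of the hindered C5–H, or the proton may be returned to C5 without facial control, so that the cis fusion persists. The fallback sets out from 4 and changes from kinetic to equilibrating enolisation: TBSOTf and Et3N in CH2Cl2 at 23 °C should give the linearly conjugated, isolable (S)-4-(tert-butyldimethylsilyloxy)-2,5,5,8a-tetramethyl-6,7,8,8a-tetrahydronaphthalen-1(5H)-one F4, which is purified and then cleaved and protonated with HF·pyridine in THF at −40 °C; this comes back to the route at 6.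

Step 4. The organometallic reagent may attack the C6 carbonyl instead of C9, or act as a base at C5 and erode the ring fusion before it adds. The fallback sets out from 6 and inverts the order of the two carbonyl additions: Luche reduction first removes the C6 carbonyl to give (4R,4aS,8aS)-4-hydroxy-2,5,5,8a-tetramethyl-4a,5,6,7,8,8a-hexahydronaphthalen-1(4H)-one F5, which fixes C5; an excess of (1-tert-butoxyvinyl)lithium with CeCl3 then adds to the only remaining ketone from the α face to give (1S,4R,4aS,8aS)-1-(1-tert-butoxyethenyl)-2,5,5,8a-tetramethyl-1,4,4a,5,6,7,8,8a-octahydronaphthalene-1,4-diol F6, and ozonolysis of its enol ether comes back to the route at 10.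

Further compounds
F1 | step 1 | 4-methyl-2-(trimethylsilyloxy)penta-1,3-diene | C=C(O[Si](C)(C)C)C=C(C)C
F2 | step 1 | (4aR,8aS)-2,5,5,8a-tetramethyl-7-(trimethylsilyloxy)-4a,5,8,8a-tetrahydronaphthalene-1,4-dione | O=C1C=C(C)C(=O)[C@@]2(C)CC(O[Si](C)(C)C)=CC(C)(C)[C@@H]12
F3 | step 1 | (4aR,8aS)-2,5,5,8a-tetramethyl-1,4-dioxo-1,4,4a,5,8,8a-hexahydronaphthalen-7-yl trifluoromethanesulfonate | O=C1C=C(C)C(=O)[C@@]2(C)CC(OS(=O)(=O)C(F)(F)F)=CC(C)(C)[C@@H]12
F4 | step 3 | (S)-4-(tert-butyldimethylsilyloxy)-2,5,5,8a-tetramethyl-6,7,8,8a-tetrahydronaphthalen-1(5H)-one | O=C1C(C)=CC(O[Si](C)(C)C(C)(C)C)=C2C(C)(C)CCC[C@]12C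
F5 | step 4 | (4R,4aS,8aS)-4-hydroxy-2,5,5,8a-tetramethyl-4a,5,6,7,8,8a-hexahydronaphthalen-1(4H)-one | O[C@@H]1C=C(C)C(=O)[C@@]2(C)CCCC(C)(C)[C@H]12
F6 | step 4 | (1S,4R,4aS,8aS)-1-(1-tert-butoxyethenyl)-2,5,5,8a-tetramethyl-1,4,4a,5,6,7,8,8a-octahydronaphthalene-1,4-diol | O[C@@H]1C=C(C)[C@@](O)(C(=C)OC(C)(C)C)[C@@]2(C)CCCC(C)(C)[C@H]12
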